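Time is what I read first in the cedar flask, and I count it in half-lives of the starting material, not in minutes. The elm run is the same charge, held cooler.

| flask | starting material | temperature | remark | time |
|---|---|---|---|---|
| cedar | 3 M | 35 °C | the very flask that is asked about, followed so far |  |
| elm | 3 M | 20 °C | run made earlier |  |
| flask | 3.0 M | 35 °C |  | 10 min |

| run | time / min | target / % | starting material / % |
|---|---|---|---|
| cedar | 0.667 | 25.9 | 59.9 |
| cedar | 2.00 | 43.8 | 21.4 |
| cedar | 4.00 | 50.7 | 4.0 |
| cedar | 5.00 | 51.9 | 1.9 |
| cedar | 8.00 | 51.4 | 1.8 |
| cedar | 10.0 | 52.3 | 0.7 |
| elm | 1.33 | 16.0 | 79.1 |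
| elm | 4.00 | 36.5 | 48.9 |
| elm | 8.00 | 49.9 | 21.8 |
| elm | 10.0 | 54.0 | 17.2 |
| elm | 15.0 | 59.8 | 6.2 |
| elm | 20.0 | 59.2 | 3.9 |

(standard deviation of a reading: 1 percentage point)

- ochre: change nothing and wait 3.0 min more
- red: at 10 min take out 90% of the target then present, then wait 3.0 min
- amber: at 10 min raise the temperature by 15 K, then wait 3.0 min

- target that was removed still counts

- target, in percent of the starting material first charged, at 10 min
- the option that brings most further target ("none" if no option brings more than 2 percentage points) (ochre / red / amber / none)
- target present, with what was taken out counted in, in percent of the starting material first charged, after ochre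
- target present, with what was taken out counted in, in percent of the starting material first charged, after amber

I take the starting material to fall first order, with rate constant k. Then the first cedar reading, 59.9% at 0.667 min, gives

k = 0.768 min⁻¹

My number is N, the count of half-lives of starting material that fit into the time looked at:

N = k × 10 min / ln 2 = 11.1

Each half-life halves what remains, so at 10 min I reckon 0.0460% left in the cedar flask. That is less than the margin 2 percentage points, so I expect ochre to bring less than the margin, and target in the cedar flask to stay near the last reading, 52.3%.

Is one number enough? The elm run, at 20.0 min, has counted 5.16 half-lives and its target reads 59.2%; the cedar flask, at 5.00 min, has counted 5.54 and its target reads 51.9%. So in these two runs a like N goes with different readings of target, and N does not tell how high target stands. In the last cedar reading 47.0% of the charge is neither target nor starting material. A plateau that sinks with heat reads like thermodynamic control, not kinetic control, so I expect red to refill target and amber to lower it.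

The forecast gives 52%, 52.3% after ochre, 47% after amber and red as best, in its words: “The plateau is lower when hot”.

The flask gives 52.6%, 52.6% after ochre, 45.1% after amber, and red as best, bringing 21 points.

    starting material → intermediate (k = 0.0130 s⁻¹, Ea = 75.0 kJ mol⁻¹)
    intermediate ⇌ target (K = 4.30, k = 0.890 s⁻¹, Ea = 84.0 kJ mol⁻¹, ΔH = −22.0 kJ mol⁻¹)
    intermediate ⇌ isomer of the product (K = 2.40, k = 0.0710 s⁻¹, Ea = 92.0 kJ mol⁻¹, ΔH = −6.00 kJ mol⁻¹)
    starting material + intermediate → side product (k = 0.00180 M⁻¹ s⁻¹, Ea = 60.0 kJ mol⁻¹)
    (constants at 35 °C)

Shortened to 2.63 min, the flask's answer has moved by 5 points, and that time is a count of 2.91 half-lives against 11.1. The neighbour flask at 10 °C keeps 54.8% starting material at 10.0 min, a count of 0.868, and its target stands at 34.3%.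

Readings and results are calculated for substances that don't exist, noise included.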